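The chain is numbered from the benzylic carbon C1. The plan cuts between the enone carbonyl carbon C5 and the vinylic carbon C6. A base-free Liebeskind–Srogl coupling joins an S-phenyl thioester carrying the arene and the C2=C3 alkene with a (Z)-alkenylboronic acid carrying the oxan-3-one ring, giving the C5 ketone directly. The step exploits the acyl–alkenyl junction of the skipped dienone: palladium inserts only into the C(O)–S bond, the ring ketone C12 stays untouched, the Z geometry of C6=C7 is carried over with retention, and the acidic C4 methylene between C2=C3 and C5=O never meets base. The oxanone comes from (R)-linalool by methacrolein aldol and 6-exo mercuricyclisation.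

Key step: step 17

Numbering: C11 (quaternary), C12 (C=O), C13, C14 (carbinol), C15 (CMe2) and the ether oxygen form the oxan-3-one ring.
Assumption: step 10 is written for the Ipc2BCl enantiomer whose enol borinate attacks the aldehyde on its Si face.
Remark: the vinyl β-lactone of step 3 is racemic; its only stereocentre becomes an alkene carbon in step 4.

Step 1
Reactants: 1 2-bromo-6-methylanisole
Product: 3 3-bromo-4-methoxy-5-methylphenol, via arylboronate 2 (not isolated)
Conditions: [Ir(OMe)(cod)]2 (1.5 mol%), 4,4'-di-tert-butyl-2,2'-bipyridine (3 mol%), HBpin, THF, 80 °C; then Oxone (2KHSO5·KHSO4·K2SO4), acetone/H2O, rt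
Reagents that add atoms: potassium peroxymonosulfate [K+].[O-]S(=O)(=O)OO
Why: Iridium-catalysed C–H borylation is sterically controlled and should borylate the only ring C–H without an ortho substituent (para to OMe), and the one-pot oxidation of the C–B bond gives the phenol.

Step 2
Reactants: 3 3-bromo-4-methoxy-5-methylphenol
Product: 4 (3-bromo-4-methoxy-5-methylphenoxy)(tert-butyl)dimethylsilane
Conditions: t-BuMe2SiCl, imidazole, DMF, rt
Reagents that add atoms: tert-butyldimethylsilyl chloride CC(C)(C)[Si](C)(C)Cl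
Why: Standard silylation of a phenol; the silyl ether tolerates the Grignard reagent of step 4.

Step 3
Reactants: 5 S-phenyl thioacetate; 6 methyl vinyl ketone
Product: 8 4-methyl-4-vinyloxetan-2-one (racemic), via lithium enolate 7 (not isolated)
Conditions: LDA, THF, −78 °C; 6, −78 → 0 °C; aq. NH4Cl
Reagents that add atoms: none
Why: Thiol ester enolate–ketone β-lactone synthesis: the enolate adds 1,2 to the ketone carbonyl at −78 °C and the aldolate closes on the thioester (4-exo-trig) with loss of thiophenolate on warming.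

Step 4
Reactants: 4 (3-bromo-4-methoxy-5-methylphenoxy)(tert-butyl)dimethylsilane; 8 4-methyl-4-vinyloxetan-2-one
Product: 10 (E)-5-[5-(tert-butyldimethylsilyloxy)-2-methoxy-3-methylphenyl]-3-methylpent-3-enoic acid, via aryl Grignard reagent 9 (not isolated)
Conditions: Mg, THF, 45 °C; then CuI (10 mol%), Me2S, −30 °C; 8, −30 → 0 °C; 1 M HCl
Reagents that add atoms: none
Why: Copper-catalysed SN2' ring opening of a β-vinyl β-lactone by a Grignard reagent: the aryl group adds to the vinyl terminus anti to the leaving carboxylate and the C2=C3 alkene should form mainly as E, the lactone reacting through the conformer in which the methyl group, not the ring CH2, lies syn to the vinyl terminus.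

Step 5
Reactants: 10 (E)-5-[5-(tert-butyldimethylsilyloxy)-2-methoxy-3-methylphenyl]-3-methylpent-3-enoic acid
Product: 11 S-phenyl (E)-5-[5-(tert-butyldimethylsilyloxy)-2-methoxy-3-methylphenyl]-3-methylpent-3-enethioate
Conditions: PhSH, DCC, DMAP (5 mol%), CH2Cl2, 0 °C
Reagents that add atoms: thiophenol Sc1ccccc1
Why: Steglich-type thioesterification (carbodiimide activation, catalytic DMAP) at 0 °C, mild enough to leave the β,γ-double bond in place.

Step 6
Reactants: 12 (R)-(−)-linalool
Product: 13 triethyl{[(3R)-3,7-dimethylocta-1,6-dien-3-yl]oxy}silane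
Conditions: Et3SiOTf, 2,6-lutidine, CH2Cl2, 0 °C
Reagents that add atoms: triethylsilyl triflate CC[Si](CC)(CC)OS(=O)(=O)C(F)(F)F
Why: Silylation of the tertiary allylic alcohol with the silyl triflate; the ether is needed for the boron aldol of step 10 and the C11 stereocentre comes unchanged from the chiral pool.

Step 7
Reactants: 13 triethyl{[(3R)-3,7-dimethylocta-1,6-dien-3-yl]oxy}silane
Product: 15 (4R)-4-methyl-4-(triethylsilyloxy)hex-5-en-1-ol, via ozonide 14 (not isolated)
Conditions: O3 (1 equiv), CH2Cl2, −78 °C; then NaBH4, MeOH, −78 → 0 °C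
Reagents that add atoms: ozone [O-][O+]=O
Why: Chemoselective ozonolysis with reductive work-up: ozone attacks the electron-rich trisubstituted alkene far faster than the monosubstituted vinyl group beside the silyloxy carbon, and NaBH4 reduces the ozonide to the primary alcohol.

Step 8
Reactants: 15 (4R)-4-methyl-4-(triethylsilyloxy)hex-5-en-1-ol
Product: 16 (3R)-6-chloro-3-methyl-3-(triethylsilyloxy)hex-1-ene
Conditions: PPh3, N-chlorosuccinimide, CH2Cl2, 0 °C → rt
Reagents that add atoms: N-chlorosuccinimide O=C1CCC(=O)N1Cl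
Why: Appel-type chlorination by SN2 displacement of the oxyphosphonium group; the chloride is chosen as the C8 handle because it survives the silver salt of step 9 and the tin hydride of step 12.

Step 9
Reactants: 16 (3R)-6-chloro-3-methyl-3-(triethylsilyloxy)hex-1-ene
Product: 17 (3R)-6-chloro-3-methyl-3-(triethylsilyloxy)hexan-2-one
Conditions: PdCl2(Quinox) (5 mol%; Quinox = 2-(4,5-dihydro-1,3-oxazol-2-yl)quinoline), AgSbF6 (12 mol%), aq. t-BuOOH, CH2Cl2, rt
Reagents that add atoms: tert-butyl hydroperoxide CC(C)(C)OO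
Why: Wacker-type oxidation in its peroxide-mediated variant, which turns terminal alkenes bearing an allylic oxygen substituent into methyl ketones; the neighbouring stereocentre is fully substituted and cannot epimerise.

Step 10
Reactants: 17 (3R)-6-chloro-3-methyl-3-(triethylsilyloxy)hexan-2-one; 18 methacrolein
Product: 20 (3S,6R)-9-chloro-3-hydroxy-2,6-dimethyl-6-(triethylsilyloxy)non-1-en-5-one, via enol borinate 19 (not isolated)
Conditions: Ipc2BCl (enantiomer chosen for the 3S configuration of 20), Et3N, Et2O, 0 °C; 18, −78 → −20 °C; then MeOH, pH 7 buffer, H2O2, 0 °C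
Reagents that add atoms: none
Why: Boron-mediated aldol reaction of an enol diisopinocampheylborinate: only the methyl side can enolise, the Ipc ligands direct the enolate to the Si face of 18 through a cyclic transition state and so set C14 as S (reagent control, little bias from the fully substituted C11), and a minor C14 epimer is a diastereomer removable by chromatography.

Step 11
Reactants: 20 (3S,6R)-9-chloro-3-hydroxy-2,6-dimethyl-6-(triethylsilyloxy)non-1-en-5-one
Product: 21 (3S,6R)-9-chloro-3,6-dihydroxy-2,6-dimethylnon-1-en-5-one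
Conditions: HF·pyridine, pyridine, THF, 0 °C → rt
Reagents that add atoms: none
Why: Fluoride-mediated cleavage of the tertiary silyl ether under buffered conditions, mild enough for the β-hydroxy ketone and the primary chloride.

Step 12
Reactants: 21 (3S,6R)-9-chloro-3,6-dihydroxy-2,6-dimethylnon-1-en-5-one
Product: 23 (2R,5S)-2-(3-chloropropyl)-5-hydroxy-2,6,6-trimethyloxan-3-one, via alkylmercury chloride 22 (not isolated)
Conditions: Hg(OCOCF3)2, CH2Cl2, 0 °C; aq. NaCl; then n-Bu3SnH, AIBN (cat.), THF, rt
Reagents that add atoms: none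
Why: Intramolecular alkoxymercuration–demercuration: the C11 hydroxyl attacks the tertiary C15 of the mercurinium ion in a 6-exo-trig Markovnikov closure without a free cation (so no pinacol-type hydride shift from C14), C15 becomes CMe2 with no new stereocentre, and tin hydride cleaves the C–Hg bond by a radical chain that spares the ketone and the primary chloride.

Step 13
Reactants: 23 (2R,5S)-2-(3-chloropropyl)-5-hydroxy-2,6,6-trimethyloxan-3-one
Product: 24 (2R,5S)-2-(3-chloropropyl)-2,6,6-trimethyl-5-(triethylsilyloxy)oxan-3-one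
Conditions: Et3SiOTf, 2,6-lutidine, CH2Cl2, −78 °C
Reagents that add atoms: triethylsilyl triflate CC[Si](CC)(CC)OS(=O)(=O)C(F)(F)F
Why: Silylation with the silyl triflate, needed for the hindered secondary hydroxyl beside the CMe2 carbon; the ether shields the hydroxyl from the organozinc reagent of step 16.

Step 14
Reactants: 24 (2R,5S)-2-(3-chloropropyl)-2,6,6-trimethyl-5-(triethylsilyloxy)oxan-3-one
Product: 25 (2R,5S)-2-(3-iodopropyl)-2,6,6-trimethyl-5-(triethylsilyloxy)oxan-3-one
Conditions: NaI, NaHCO3, acetone, reflux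
Reagents that add atoms: sodium iodide [Na+].[I-]
Why: Finkelstein halide exchange (SN2 at the primary carbon, driven by precipitation of NaCl) gives the iodide needed for zinc insertion.

Step 15
Reactants: 26 propyne
Product: 28 2-[(Z)-2-bromoprop-1-enyl]-4,4,5,5-tetramethyl-1,3,2-dioxaborolane, via alkenyldibromoborane 27 (not isolated)
Conditions: BBr3, CH2Cl2, −78 °C → rt; then pinacol, −78 °C → rt
Reagents that add atoms: boron tribromide BrB(Br)Br; pinacol CC(C)(O)C(C)(C)O
Why: Haloboration: BBr3 adds syn across propyne with boron at the terminal carbon, which fixes Br and B cis (Z), and esterification with pinacol at low temperature should preserve this geometry.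

Step 16
Reactants: 25 (2R,5S)-2-(3-iodopropyl)-2,6,6-trimethyl-5-(triethylsilyloxy)oxan-3-one; 28 2-[(Z)-2-bromoprop-1-enyl]-4,4,5,5-tetramethyl-1,3,2-dioxaborolane
Product: 31 [(Z)-2-methyl-5-[(2R,5S)-2,6,6-trimethyl-3-oxo-5-(triethylsilyloxy)oxan-2-yl]pent-1-enyl]boronic acid, via alkylzinc iodide 29 (not isolated), via alkenyl pinacol boronate 30 (not isolated)
Conditions: Zn dust (activated with BrCH2CH2Br and Me3SiCl), LiCl, THF, 35 °C; then 28, Pd(P(t-Bu)3)2 (2 mol%), rt; work-up; then NaIO4, NH4OAc, acetone/H2O, rt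
Reagents that add atoms: water O
Why: LiCl-promoted zinc insertion into the primary C–I bond (ketone and silyl ether tolerated) followed by Negishi coupling, which replaces the bromine of 28 by the alkyl group with retention so that C8 ends cis to boron, and periodate cleavage of the pinacol ester to the boronic acid.

Step 17
Reactants: 11 S-phenyl (E)-5-[5-(tert-butyldimethylsilyloxy)-2-methoxy-3-methylphenyl]-3-methylpent-3-enethioate; 31 [(Z)-2-methyl-5-[(2R,5S)-2,6,6-trimethyl-3-oxo-5-(triethylsilyloxy)oxan-2-yl]pent-1-enyl]boronic acid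
Product: 32 (2R,5S)-2-[(4Z,8E)-10-[5-(tert-butyldimethylsilyloxy)-2-methoxy-3-methylphenyl]-4,8-dimethyl-6-oxodeca-4,8-dienyl]-2,6,6-trimethyl-5-(triethylsilyloxy)oxan-3-one
Conditions: Pd2(dba)3 (2.5 mol%), P(2-furyl)3 (10 mol%), Cu(O2C-2-thienyl) (1.5 equiv), THF, rt, argon
Reagents that add atoms: none
Why: Liebeskind–Srogl thioester–boronic acid ketone synthesis: zerovalent palladium inserts into the C(O)–S bond of 11, the monovalent copper carboxylate binds the thiolate and activates boron, the alkenyl group moves to palladium with retention, and reductive elimination forms the C5–C6 bond. No ring is closed and no stereocentre is formed; the C6=C7 geometry is the Z geometry of 31, carried through unchanged. The step needs chemoselectivity for the thioester over the C12 ketone, both silyl ethers and both alkenes, which the neutral medium and the exclusive reactivity of palladium toward the C–S bond should secure. It also needs C2=C3 to stay out of conjugation, and the absence of base leaves the doubly activated C4 methylene untouched. Room temperature and fast copper-assisted transmetalation are chosen so that the acylpalladium intermediate does not lose CO.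

Step 18
Reactants: 32 (2R,5S)-2-[(4Z,8E)-10-[5-(tert-butyldimethylsilyloxy)-2-methoxy-3-methylphenyl]-4,8-dimethyl-6-oxodeca-4,8-dienyl]-2,6,6-trimethyl-5-(triethylsilyloxy)oxan-3-one
Product: 33 (2R,5S)-5-hydroxy-2-[(4Z,8E)-10-(5-hydroxy-2-methoxy-3-methylphenyl)-4,8-dimethyl-6-oxodeca-4,8-dienyl]-2,6,6-trimethyloxan-3-one (CNP0268050.1)
Conditions: n-Bu4NF, AcOH (1:1), THF, 0 °C
Reagents that add atoms: none
Why: Fluoride desilylation of the aryl and the secondary silyl ether; buffering with acetic acid keeps the medium near neutral so that the β-hydroxy ketone should not eliminate and neither double bond should move or isomerise.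

Compound list
1 | 2-bromo-6-methylanisole | COc1c(C)cccc1Br | starting material
2 | 2-(3-bromo-4-methoxy-5-methylphenyl)-4,4,5,5-tetramethyl-1,3,2-dioxaborolane | COc1c(C)cc(cc1Br)B1OC(C)(C)C(C)(C)O1 | intermediate
3 | 3-bromo-4-methoxy-5-methylphenol | COc1c(C)cc(O)cc1Br | intermediate
4 | (3-bromo-4-methoxy-5-methylphenoxy)(tert-butyl)dimethylsilane | COc1c(C)cc(O[Si](C)(C)C(C)(C)C)cc1Br | intermediate
5 | S-phenyl thioacetate | CC(=O)Sc1ccccc1 | starting material
6 | methyl vinyl ketone | CC(=O)C=C | starting material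
7 | lithium 1-(phenylsulfanyl)ethenolate | [Li+].[O-]C(=C)Sc1ccccc1 | intermediate
8 | 4-methyl-4-vinyloxetan-2-one (racemic) | CC1(C=C)CC(=O)O1 | intermediate
9 | [5-(tert-butyldimethylsilyloxy)-2-methoxy-3-methylphenyl]magnesium bromide | COc1c(C)cc(O[Si](C)(C)C(C)(C)C)cc1[Mg]Br | intermediate
10 | (E)-5-[5-(tert-butyldimethylsilyloxy)-2-methoxy-3-methylphenyl]-3-methylpent-3-enoic acid | COc1c(C)cc(O[Si](C)(C)C(C)(C)C)cc1C/C=C(\C)CC(=O)O | intermediate
11 | S-phenyl (E)-5-[5-(tert-butyldimethylsilyloxy)-2-methoxy-3-methylphenyl]-3-methylpent-3-enethioate | COc1c(C)cc(O[Si](C)(C)C(C)(C)C)cc1C/C=C(\C)CC(=O)Sc1ccccc1 | intermediate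
12 | (R)-(−)-linalool, (3R)-3,7-dimethylocta-1,6-dien-3-ol | CC(C)=CCC[C@@](C)(O)C=C | starting material
13 | triethyl{[(3R)-3,7-dimethylocta-1,6-dien-3-yl]oxy}silane | CC(C)=CCC[C@@](C)(O[Si](CC)(CC)CC)C=C | intermediate
14 | 3,3-dimethyl-5-[(3R)-3-methyl-3-(triethylsilyloxy)pent-4-enyl]-1,2,4-trioxolane (ozonide) | CC1(C)OOC(CC[C@@](C)(O[Si](CC)(CC)CC)C=C)O1 | intermediate
15 | (4R)-4-methyl-4-(triethylsilyloxy)hex-5-en-1-ol | OCCC[C@@](C)(O[Si](CC)(CC)CC)C=C | intermediate
16 | (3R)-6-chloro-3-methyl-3-(triethylsilyloxy)hex-1-ene | ClCCC[C@@](C)(O[Si](CC)(CC)CC)C=C | intermediate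
17 | (3R)-6-chloro-3-methyl-3-(triethylsilyloxy)hexan-2-one | ClCCC[C@@](C)(O[Si](CC)(CC)CC)C(C)=O | intermediate
18 | methacrolein | CC(=C)C=O | starting material
19 | diisopinocampheyl enol borinate of 17 (the SMILES omits the configuration of the Ipc groups) | C=C(OB(C1CC2CC(C1C)C2(C)C)C1CC2CC(C1C)C2(C)C)[C@@](C)(CCCCl)O[Si](CC)(CC)CC | intermediate
20 | (3S,6R)-9-chloro-3-hydroxy-2,6-dimethyl-6-(triethylsilyloxy)non-1-en-5-one | ClCCC[C@@](C)(O[Si](CC)(CC)CC)C(=O)C[C@H](O)C(C)=C | intermediate
21 | (3S,6R)-9-chloro-3,6-dihydroxy-2,6-dimethylnon-1-en-5-one | ClCCC[C@@](C)(O)C(=O)C[C@H](O)C(C)=C | intermediate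
22 | (2R,5S)-6-(chloromercuriomethyl)-2-(3-chloropropyl)-5-hydroxy-2,6-dimethyloxan-3-one (both C6 epimers) | ClCCC[C@@]1(C)OC(C)(C[Hg]Cl)[C@@H](O)CC1=O | intermediate
23 | (2R,5S)-2-(3-chloropropyl)-5-hydroxy-2,6,6-trimethyloxan-3-one | ClCCC[C@@]1(C)OC(C)(C)[C@@H](O)CC1=O | intermediate
24 | (2R,5S)-2-(3-chloropropyl)-2,6,6-trimethyl-5-(triethylsilyloxy)oxan-3-one | ClCCC[C@@]1(C)OC(C)(C)[C@@H](O[Si](CC)(CC)CC)CC1=O | intermediate
25 | (2R,5S)-2-(3-iodopropyl)-2,6,6-trimethyl-5-(triethylsilyloxy)oxan-3-one | ICCC[C@@]1(C)OC(C)(C)[C@@H](O[Si](CC)(CC)CC)CC1=O | intermediate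
26 | propyne | CC#C | starting material
27 | dibromo[(Z)-2-bromoprop-1-enyl]borane | C/C(Br)=C/B(Br)Br | intermediate
28 | 2-[(Z)-2-bromoprop-1-enyl]-4,4,5,5-tetramethyl-1,3,2-dioxaborolane | C/C(Br)=C/B1OC(C)(C)C(C)(C)O1 | intermediate
29 | {3-[(2R,5S)-2,6,6-trimethyl-3-oxo-5-(triethylsilyloxy)oxan-2-yl]propyl}zinc iodide | I[Zn]CCC[C@@]1(C)OC(C)(C)[C@@H](O[Si](CC)(CC)CC)CC1=O | intermediate
30 | (2R,5S)-2,6,6-trimethyl-2-[(Z)-4-methyl-5-(4,4,5,5-tetramethyl-1,3,2-dioxaborolan-2-yl)pent-4-enyl]-5-(triethylsilyloxy)oxan-3-one | CC1(C)OB(OC1(C)C)/C=C(/C)CCC[C@@]1(C)OC(C)(C)[C@@H](O[Si](CC)(CC)CC)CC1=O | intermediate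
31 | [(Z)-2-methyl-5-[(2R,5S)-2,6,6-trimethyl-3-oxo-5-(triethylsilyloxy)oxan-2-yl]pent-1-enyl]boronic acid | OB(O)/C=C(/C)CCC[C@@]1(C)OC(C)(C)[C@@H](O[Si](CC)(CC)CC)CC1=O | intermediate
32 | (2R,5S)-2-[(4Z,8E)-10-[5-(tert-butyldimethylsilyloxy)-2-methoxy-3-methylphenyl]-4,8-dimethyl-6-oxodeca-4,8-dienyl]-2,6,6-trimethyl-5-(triethylsilyloxy)oxan-3-one | COc1c(C)cc(O[Si](C)(C)C(C)(C)C)cc1C/C=C(\C)CC(=O)/C=C(/C)CCC[C@@]1(C)OC(C)(C)[C@@H](O[Si](CC)(CC)CC)CC1=O | intermediate
33 | (2R,5S)-5-hydroxy-2-[(4Z,8E)-10-(5-hydroxy-2-methoxy-3-methylphenyl)-4,8-dimethyl-6-oxodeca-4,8-dienyl]-2,6,6-trimethyloxan-3-one | COc1c(C)cc(O)cc1C/C=C(\C)CC(=O)/C=C(/C)CCC[C@@]1(C)OC(C)(C)[C@@H](O)CC1=O | target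

Total step count: 18. Longest linear sequence: 12 steps, from (R)-linalool 12 to 33 (steps 6 to 14, then 16, 17 and 18).

Steps most likely to fail

Step 17 (key step). The β,γ-unsaturated acylpalladium intermediate may lose CO before transmetalation, boron-to-palladium transfer may be slow and let protodeboronation compete, and long exposure to the copper salt may move C2=C3 into conjugation or isomerise C6=C7 from Z to E. The fallback sets out from 30 and 11 and comes back at 32. Boronate 30, isolated this time, is treated with NaOH and I2 (THF/H2O, 0 °C), which should give with retention the vinyl iodide (2R,5S)-2-[(Z)-5-iodo-4-methylpent-4-enyl]-2,6,6-trimethyl-5-(triethylsilyloxy)oxan-3-one F1. Thioester 11 is reduced with Et3SiH over Pd/C (acetone, rt; Fukuyama reduction) to the aldehyde F2. A Nozaki–Hiyama–Kishi coupling of F1 and F2 (CrCl2, NiCl2 cat., DMSO/THF, rt) forms the same C5–C6 bond. The organochromium reagent adds to the aldehyde only, leaves the ring ketone alone and keeps the alkene geometry, and should give the allylic alcohol F3 as a mixture of C5 epimers. Oxidation with Dess–Martin periodinane (NaHCO3, CH2Cl2, 0 °C) converges both epimers on 32.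

Step 10. Facial selectivity at the aldehyde may be poor if reagent control is weak or mismatched next to the fully substituted silyloxy carbon, and enolisation of the hindered ketone may be slow. The fallback sets out from 17 and comes back at 20. Ketone 17 is converted with Me3SiOTf and Et3N (CH2Cl2, 0 °C) into the silyl enol ether F4. A Mukaiyama aldol reaction of F4 with methacrolein 18 is run under a chiral boron Lewis acid that controls the aldehyde face from outside through an open transition state (B-butyl oxazaborolidinone from N-tosyltryptophan, the enantiomer that leaves the Si face open, EtCN, −78 °C). It should give the silyl ether F5. Citric acid in MeOH cleaves only the secondary trimethylsilyl ether and gives 20.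

Step 9. Oxypalladation may be slow at a vinyl group flanked by a fully substituted carbon, Markovnikov selectivity may erode toward the aldehyde, and the triethylsilyl ether may be lost in the cationic palladium/peroxide medium. The fallback sets out from 16 and comes back at 17. A Mukaiyama hydration (Co(acac)2 cat., PhSiH3, O2, i-PrOH, rt) places oxygen at the internal carbon by radical hydrogen-atom transfer, whatever the steric demand of the neighbouring centre, and should give the alcohol F6 as a mixture of C2 epimers. Dess–Martin periodinane (CH2Cl2, rt) oxidises F6 to 17.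

Further compounds
F1 | step 17 | (2R,5S)-2-[(Z)-5-iodo-4-methylpent-4-enyl]-2,6,6-trimethyl-5-(triethylsilyloxy)oxan-3-one | I/C=C(/C)CCC[C@@]1(C)OC(C)(C)[C@@H](O[Si](CC)(CC)CC)CC1=O
F2 | step 17 | (E)-5-[5-(tert-butyldimethylsilyloxy)-2-methoxy-3-methylphenyl]-3-methylpent-3-enal | COc1c(C)cc(O[Si](C)(C)C(C)(C)C)cc1C/C=C(\C)CC=O
F3 | step 17 | (2R,5S)-2-[(4Z,8E)-10-[5-(tert-butyldimethylsilyloxy)-2-methoxy-3-methylphenyl]-6-hydroxy-4,8-dimethyldeca-4,8-dienyl]-2,6,6-trimethyl-5-(triethylsilyloxy)oxan-3-one (both carbinol epimers) | COc1c(C)cc(O[Si](C)(C)C(C)(C)C)cc1C/C=C(\C)CC(O)/C=C(/C)CCC[C@@]1(C)OC(C)(C)[C@@H](O[Si](CC)(CC)CC)CC1=O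
F4 | step 10 | {[(3R)-6-chloro-3-methyl-3-(triethylsilyloxy)hex-1-en-2-yl]oxy}trimethylsilane | C=C(O[Si](C)(C)C)[C@@](C)(CCCCl)O[Si](CC)(CC)CC
F5 | step 10 | (3S,6R)-9-chloro-2,6-dimethyl-6-(triethylsilyloxy)-3-(trimethylsilyloxy)non-1-en-5-one | ClCCC[C@@](C)(O[Si](CC)(CC)CC)C(=O)C[C@H](O[Si](C)(C)C)C(C)=C
F6 | step 9 | (3R)-6-chloro-3-methyl-3-(triethylsilyloxy)hexan-2-ol (both C2 epimers) | ClCCC[C@@](C)(O[Si](CC)(CC)CC)C(C)O
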